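## Retrosynthetic overview

1. The last bond made joins the carbinol carbon to ring A C1. Both ends are acceptor carbons: the aldehyde carbon of a ring B enal and the SN2′ end of a ring A allylic bromide. The allyl unit is used in its reversed, donor form (allylchromium). This one step sets both new stereocentres and creates the exocyclic methylene.
2. Ring A allylic bromide ⇐ allylic alcohol (bromination with transposition) ⇐ ring-closing metathesis ⇐ prenyl bromide + 2-methylidenepent-4-enal ⇐ pent-4-enal + formaldehyde.
3. Ring B enal ⇐ equatorial bromide by SN2 inversion of an axial mesylate ⇐ trans-diaxial diol ⇐ epoxides ⇐ Vilsmeier formylation of (S)-limonene, whose stereocentre controls ring B.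
4. Ring order: ring B is bought with (S)-limonene. Ring A is closed by metathesis at the fragment stage. No ring is formed after the coupling.

Assumption: the (S,S) ligand of step 9 is taken to send the allyl group to the Si face of the aldehyde; if the first run shows the opposite sense, its mirror image from D-valinol is used and nothing else changes.

## Route

Step 1
Reactants: 1 (S)-(−)-limonene
Product: 3 (2E)-3-[(1S)-4-methylcyclohex-3-en-1-yl]but-2-enal, via alkenyliminium chloride 2 (not isolated)
Conditions: POCl3 (1.2 equiv), DMF, 0 to 60 °C; then ice-water, rt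
Reagents that add atoms: N,N-dimethylformamide CN(C)C=O; water O
Why: Vilsmeier–Haack formylation, in which the chloroiminium ion attacks the terminal CH2 of the accessible 1,1-disubstituted alkene, proton loss and hydrolysis give the conjugated enal as the E isomer (formyl group away from the ring), and the limonene stereocentre is untouched.

Step 2
Reactants: 3 (2E)-3-[(1S)-4-methylcyclohex-3-en-1-yl]but-2-enal
Product: 5 (2E)-3-[(1S,3R,4R)-3,4-dihydroxy-4-methylcyclohexyl]but-2-enal, via epoxide mixture 4 (not isolated)
Conditions: mCPBA (1.05 equiv), CH2Cl2, 0 °C; then THF, 1 M aq. H2SO4, rt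
Reagents that add atoms: 3-chloroperoxybenzoic acid O=C(OO)c1cccc(Cl)c1; water O
Why: Prilezhaev epoxidation of the only electron-rich alkene, then acid-catalysed trans-diaxial (Fürst–Plattner) opening, in which water attacks the tertiary carbon of one epoxide and the secondary carbon of the other, so both converge on one diol with the tertiary OH axial and cis to the side chain (4R).

Step 3
Reactants: 5 (2E)-3-[(1S,3R,4R)-3,4-dihydroxy-4-methylcyclohexyl]but-2-enal
Product: 6 (1R,2R,5S)-2-hydroxy-2-methyl-5-[(2E)-4-oxobut-2-en-2-yl]cyclohexyl methanesulfonate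
Conditions: MsCl (1.1 equiv), pyridine, CH2Cl2, 0 °C
Reagents that add atoms: methanesulfonyl chloride CS(=O)(=O)Cl
Why: Chemoselective O-sulfonylation, in which only the secondary alcohol reacts because the tertiary one is too hindered, and no stereocentre is touched.

Step 4
Reactants: 6 (1R,2R,5S)-2-hydroxy-2-methyl-5-[(2E)-4-oxobut-2-en-2-yl]cyclohexyl methanesulfonate
Product: 7 (2E)-3-[(1S,3S,4R)-3-bromo-4-hydroxy-4-methylcyclohexyl]but-2-enal
Conditions: LiBr (5 equiv), DMF, 70 °C
Reagents that add atoms: lithium bromide [Li+].[Br-]
Why: SN2 displacement of the axial mesylate by non-basic bromide with clean inversion places bromine equatorial and cis to the tertiary OH (3S), an arrangement that bromonium or epoxide opening cannot give.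

Step 5
Reactants: 8 pent-4-enal
Product: 9 2-methylidenepent-4-enal
Conditions: 37 % aq. HCHO, pyrrolidine (10 mol %), propionic acid (10 mol %), iPrOH, 45 °C
Reagents that add atoms: formaldehyde C=O
Why: Organocatalytic Mannich-type α-methylenation, in which the enamine of 8 adds to the formaldehyde iminium ion and β-elimination of the amine gives the 2-substituted acrolein; no stereocentre is formed.

Step 6
Reactants: 9 2-methylidenepent-4-enal; 10 1-bromo-3-methylbut-2-ene (prenyl bromide)
Product: 12 3,3-dimethyl-5-methylideneocta-1,7-dien-4-ol (racemic), via prenylzinc bromide 11 (not isolated)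
Conditions: Zn dust, THF/sat. aq. NH4Cl, 0 °C to rt
Reagents that add atoms: none
Why: Zinc Barbier allylation, in which 11 adds 1,2 through its γ-carbon (SE2′, six-membered transition state) and so bonds the gem-dimethyl carbon to the carbonyl carbon; the racemic carbinol centre does not matter because it is erased in step 8.

Step 7
Reactants: 12 3,3-dimethyl-5-methylideneocta-1,7-dien-4-ol
Product: 13 2,2-dimethyl-6-methylidenecyclohex-3-en-1-ol (racemic)
Conditions: second-generation Grubbs catalyst (3 mol %), 1,4-benzoquinone (10 mol %), CH2Cl2 (0.01 M), 40 °C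
Reagents that add atoms: none
Why: Ring-closing metathesis of the two monosubstituted alkenes closes ring A and places the skipped diene unambiguously, while the 1,1-disubstituted alkene is a spectator because closure onto it would give a three- or four-membered ring.

Step 8
Reactants: 13 2,2-dimethyl-6-methylidenecyclohex-3-en-1-ol
Product: 14 1-(bromomethyl)-3,3-dimethylcyclohexa-1,4-diene
Conditions: PBr3 (0.4 equiv), pyridine (0.1 equiv), Et2O, −20 to 0 °C
Reagents that add atoms: phosphorus tribromide BrP(Br)Br
Why: Allylic bromination with transposition (SN2′), in which direct substitution at the neopentyl ring carbon is blocked and bromide enters at the exocyclic CH2; any untransposed bromide would give the same allylmetal in step 9.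

Step 9
Reactants: 14 1-(bromomethyl)-3,3-dimethylcyclohexa-1,4-diene (1.5 equiv); 7 (2E)-3-[(1S,3S,4R)-3-bromo-4-hydroxy-4-methylcyclohexyl]but-2-enal
Product: 17 (1R,2E)-3-[(1S,3S,4R)-3-bromo-4-hydroxy-4-methylcyclohexyl]-1-[(1R)-2,2-dimethyl-6-methylidenecyclohex-3-en-1-yl]but-2-en-1-ol, via allylchromium dichloride 15 (not isolated), via trimethylsilyl ether 16 (not isolated)
Conditions: CrCl2 (10 mol %), (S,S)-1,8-bis(4-isopropyl-4,5-dihydrooxazol-2-yl)-3,6-diphenyl-9H-carbazole (12 mol %), iPr2NEt (30 mol %), Mn powder (3 equiv), Me3SiCl (2 equiv), THF, 0 °C to rt; then citric acid, MeOH, 0 °C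
Reagents that add atoms: none
Why: Proposed new method: the aldehyde carbon of 7 and the ring carbon of 14 (the SN2′ end of the allylic bromide) are both acceptor carbons, and two one-electron transfers from divalent chromium turn the allyl cation synthon into its reversed-polarity donor 15 (a d3 donor, the hydrocarbon counterpart of a homoenolate), which adds through its ring carbon in a closed chair transition state, so that the ring-locked E geometry enforces the anti pair, allylic transposition creates the exocyclic methylene, and the chromium-bound bis(oxazoline) selects the Si face of the aldehyde to give the (1R) carbinol and the (1R) ring carbon, while Mn regenerates divalent chromium, Me3SiCl releases the catalyst as 16, and the secondary alkyl bromide, the tertiary alcohol and the other alkenes are inert to organochromium reagents; the closest known reaction type is the chromium-catalysed asymmetric Nozaki–Hiyama allylation and crotylation of aldehydes with allylic bromides.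

## Compound list

1 | (S)-(−)-limonene, (4S)-1-methyl-4-(prop-1-en-2-yl)cyclohex-1-ene | C=C(C)[C@H]1CCC(C)=CC1 | starting material
2 | (2E)-N,N-dimethyl-3-[(1S)-4-methylcyclohex-3-en-1-yl]but-2-en-1-iminium chloride | C[N+](C)=C/C=C(\C)[C@H]1CCC(C)=CC1.[Cl-] | intermediate
3 | (2E)-3-[(1S)-4-methylcyclohex-3-en-1-yl]but-2-enal | O=C/C=C(\C)[C@H]1CCC(C)=CC1 | intermediate
4 | (2E)-3-[(3S)-6-methyl-7-oxabicyclo[4.1.0]heptan-3-yl]but-2-enal, both epoxide faces | O=C/C=C(\C)[C@H]1CCC2(C)OC2C1 | intermediate
5 | (2E)-3-[(1S,3R,4R)-3,4-dihydroxy-4-methylcyclohexyl]but-2-enal | O=C/C=C(\C)[C@H]1CC[C@@](C)(O)[C@H](O)C1 | intermediate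
6 | (1R,2R,5S)-2-hydroxy-2-methyl-5-[(2E)-4-oxobut-2-en-2-yl]cyclohexyl methanesulfonate | O=C/C=C(\C)[C@H]1CC[C@@](C)(O)[C@H](OS(C)(=O)=O)C1 | intermediate
7 | (2E)-3-[(1S,3S,4R)-3-bromo-4-hydroxy-4-methylcyclohexyl]but-2-enal | O=C/C=C(\C)[C@H]1CC[C@@](C)(O)[C@@H](Br)C1 | intermediate
8 | pent-4-enal | C=CCCC=O | starting material
9 | 2-methylidenepent-4-enal | C=CCC(=C)C=O | intermediate
10 | 1-bromo-3-methylbut-2-ene (prenyl bromide) | CC(C)=CCBr | starting material
11 | (3-methylbut-2-en-1-yl)zinc bromide | CC(C)=CC[Zn]Br | intermediate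
12 | 3,3-dimethyl-5-methylideneocta-1,7-dien-4-ol (racemic) | C=CCC(=C)C(O)C(C)(C)C=C | intermediate
13 | 2,2-dimethyl-6-methylidenecyclohex-3-en-1-ol (racemic) | C=C1CC=CC(C)(C)C1O | intermediate
14 | 1-(bromomethyl)-3,3-dimethylcyclohexa-1,4-diene | BrCC1=CC(C)(C)C=CC1 | intermediate
15 | [(3,3-dimethylcyclohexa-1,4-dien-1-yl)methyl]chromium dichloride, carried by the chiral ligand (ligand not drawn) | Cl[Cr](Cl)CC1=CC(C)(C)C=CC1 | intermediate
16 | trimethylsilyl ether of 17 at the secondary carbinol | C=C1CC=CC(C)(C)[C@@H]1[C@H](O[Si](C)(C)C)/C=C(\C)[C@H]1CC[C@@](C)(O)[C@@H](Br)C1 | intermediate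
17 | (1R,2E)-3-[(1S,3S,4R)-3-bromo-4-hydroxy-4-methylcyclohexyl]-1-[(1R)-2,2-dimethyl-6-methylidenecyclohex-3-en-1-yl]but-2-en-1-ol | C=C1CC=CC(C)(C)[C@@H]1[C@H](O)/C=C(\C)[C@H]1CC[C@@](C)(O)[C@@H](Br)C1 | target

## Step count and risks

Total step count: 9.

Longest linear sequence: 5 steps (1 → 3 → 5 → 6 → 7 → 17, or 8 → 9 → 12 → 13 → 14 → 17).

**Most likely to fail, first: step 9.**
- The ring carbon that must bond lies next to a quaternary carbon.
- No chiral chromium catalyst has been tested on a ring-locked, β,γ-disubstituted allyl unit.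
- 14 can dimerise.

The fallback sets out from 14 and 7 and comes back to the route at 17. 14 is borylated with B2pin2 and Pd2(dba)3 (1 mol %) in toluene at 60 °C. This gives the storable allyl donor 2-[(3,3-dimethylcyclohexa-1,4-dien-1-yl)methyl]-4,4,5,5-tetramethyl-1,3,2-dioxaborolane F1, which is still the polarity-reversed form of the allyl unit. F1 and 7 are then joined in toluene at −30 °C under 5 mol % of the chiral phosphoric acid (S)-3,3′-bis(2,4,6-triisopropylphenyl)-1,1′-binaphthyl-2,2′-diyl hydrogen phosphate. In this Brønsted-acid-catalysed allylboration the closed chair gives the same anti pair. Here an organic acid, not a metal-bound ligand, selects the Si face. The first product is the pinacol borate ester of 17 F2, which aqueous NaHCO3 hydrolyses to 17.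

**Second: step 4.**
- The carbon under attack is flanked by a fully substituted carbon.
- The anti-periplanar tertiary OH can close to the epoxide, which bromide would reopen to the unwanted trans-diaxial bromohydrin.
- E2 elimination also competes.

The fallback sets out from 5 and comes back at 7. The diol is tied up with SO2Cl2 and Et3N in CH2Cl2 at −78 °C as the trans-fused cyclic sulfate of diol 5 F3, so the tertiary oxygen can no longer form an epoxide. LiBr in refluxing THF opens F3 at the secondary carbon with inversion to the lithium salt of the tertiary sulfate monoester of 7 F4. Catalytic H2SO4 in wet THF then hydrolyses F4 to 7.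

**Third: step 1.**
- Formylation of an unactivated alkene gives moderate yields, E/Z mixtures and some double formylation.

The fallback sets out from 1 and comes back at 3.
- The less hindered isopropenyl alkene is cleaved with OsO4 (1 mol %), NaIO4 and 2,6-lutidine in dioxane/water to 1-[(1S)-4-methylcyclohex-3-en-1-yl]ethan-1-one F5.
- Horner–Wadsworth–Emmons olefination with triethyl phosphonoacetate and NaH in THF gives ethyl (2E)-3-[(1S)-4-methylcyclohex-3-en-1-yl]but-2-enoate F6, and the minor Z isomer is removed by chromatography.
- DIBAL-H in CH2Cl2 at −78 °C gives (2E)-3-[(1S)-4-methylcyclohex-3-en-1-yl]but-2-en-1-ol F7.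
- MnO2 in CH2Cl2 oxidises F7 to 3.

## Further compounds

F1 | step 9 | 2-[(3,3-dimethylcyclohexa-1,4-dien-1-yl)methyl]-4,4,5,5-tetramethyl-1,3,2-dioxaborolane | CC1(C)OB(CC2=CC(C)(C)C=CC2)OC1(C)C
F2 | step 9 | pinacol borate ester of 17 | C=C1CC=CC(C)(C)[C@@H]1[C@H](OB1OC(C)(C)C(C)(C)O1)/C=C(\C)[C@H]1CC[C@@](C)(O)[C@@H](Br)C1
F3 | step 4 | trans-fused cyclic sulfate of diol 5 | O=C/C=C(\C)[C@H]1CC[C@@]2(C)OS(=O)(=O)O[C@@H]2C1
F4 | step 4 | lithium salt of the tertiary sulfate monoester of 7 | O=C/C=C(\C)[C@H]1CC[C@@](C)(OS(=O)(=O)[O-])[C@@H](Br)C1.[Li+]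
F5 | step 1 | 1-[(1S)-4-methylcyclohex-3-en-1-yl]ethan-1-one | CC(=O)[C@H]1CCC(C)=CC1
F6 | step 1 | ethyl (2E)-3-[(1S)-4-methylcyclohex-3-en-1-yl]but-2-enoate | CCOC(=O)/C=C(\C)[C@H]1CCC(C)=CC1
F7 | step 1 | (2E)-3-[(1S)-4-methylcyclohex-3-en-1-yl]but-2-en-1-ol | OC/C=C(\C)[C@H]1CCC(C)=CC1
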